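**Plan**
- Retrosynthetic cuts: the C3 ester and the C11–O aryl ether (isofraxidin) first, then C9–C11 (back to a C9 ketone), then C1–C10 and C4–C5 together in one [4+2].
- Enabling feature: ring B (C5–C10) carries C6=O, C7=C8 with the C8 methyl, the C10 methyl and a C9 that can be a carbonyl. This is the pattern of 2,6-dimethyl-1,4-benzoquinone, used here as its C6 dimethyl monoketal so that only the C9 carbonyl activates the dienophile and C6/C9 stay differentiated.
- Forward order: ring B is bought as an arene and dearomatised; ring A (C1–C4) is closed onto C5/C10 by cycloaddition with 3-silyloxy-4-methylpenta-1,3-diene; C11 is added at C9; the ring fusion is turned trans; the coumarin and the isovalerate come last.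
- Stereochemistry: C10 (with C5 cis) from the chiral titanium catalyst; C9 from convex-face hydroboration of the cis-fused diene; C5 is then inverted by enolisation through C6=O; C3 from equatorial hydride delivery to the trans-fused 3-ketone.

Key step: step 3

Convention: drimane numbering throughout (ring A C1–C5 and C10, ring B C5–C10, C11 on C9); β is the face of the C10 methyl group. The target is (3R,5R,9R,10R), i.e. 3α-O, 5α-H, 9β-H (C11 α), 10β-CH3.
Assumption: the BINOL–titanium catalyst is used as the enantiomer that delivers the (5R,10S) adduct 5.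

**Step 1**
Reactants: 1 4-methylpent-1-en-3-one
Product: 2 tert-butyldimethyl[(4-methylpenta-1,3-dien-3-yl)oxy]silane
Conditions: TBSOTf, Et3N, CH2Cl2, 0 °C → rt
Reagents that add atoms: tert-butyldimethylsilyl trifluoromethanesulfonate, CC(C)(C)[Si](C)(C)OS(=O)(=O)C(F)(F)F
Why: Soft enolisation to a silyl enol ether; the isopropyl methine is the only enolisable position, so a single 2-silyloxydiene without stereoisomers should form.

**Step 2**
Reactants: 3 4-methoxy-2,6-dimethylphenol
Product: 4 4,4-dimethoxy-2,6-dimethylcyclohexa-2,5-dien-1-one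
Conditions: PhI(OAc)2, MeOH, 0 °C → rt
Reagents that add atoms: methanol, CO
Why: Oxidative dearomatisation of a para-alkoxyphenol with a hypervalent iodine reagent in methanol, the standard entry to quinone monoketals, with methanol adding para to the oxidised phenol.

**Step 3**
Reactants: 2 tert-butyldimethyl[(4-methylpenta-1,3-dien-3-yl)oxy]silane; 4 4,4-dimethoxy-2,6-dimethylcyclohexa-2,5-dien-1-one
Product: 5 (5R,10S)-3-(tert-butyldimethylsilyloxy)-6,6-dimethoxy-11-nor-5β-drima-2,7-dien-9-one (cis-fused: 5β-H and 10β-CH3)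
Conditions: BINOL (20 mol %, enantiomer as required for 5), TiCl2(O-i-Pr)2 (20 mol %), 4 Å MS, CH2Cl2, −30 → 0 °C
Reagents that add atoms: none
Why: The tetravalent titanium Lewis acid binds the only carbonyl of 4 (the future C9=O) and the diene adds across the C5=C10 alkene in a strongly asynchronous [4+2], the C4–C5 bond leading as a Mukaiyama–Michael-like bond from the silyloxy-activated CMe2 terminus and C1–C10 following. The closest known reaction type is the BINOL–titanium-catalysed enantioselective Diels–Alder reaction of 1,4-quinone monoketals, together with Lewis-acid [4+2]/double-Michael annulations of 2-silyloxydienes with enones. Ring A closes as a six-membered ring by intermolecular [4+2] cycloaddition, which in the stepwise limit is a 6-endo-trig Michael closure of the titanium enolate onto the vinyl oxocarbenium. C5 is set by the catalyst, which distinguishes the two enantiotopic faces of the C2v-symmetric dienone, and C10 follows from suprafacial (cis) addition to the alkene. The selectivity needed is regiochemical: with C6 masked as a ketal only C9=O can be activated, so the unsubstituted β-carbon (C5) takes the nucleophilic CMe2 terminus and the methyl-bearing α-carbon (C10) takes the vinyl terminus. The ketal also blocks aromatisation to a hydroquinone after the first bond and keeps C6 and C9 differentiated for the later steps.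

**Step 4**
Reactants: 5 (5R,10S)-3-(tert-butyldimethylsilyloxy)-6,6-dimethoxy-11-nor-5β-drima-2,7-dien-9-one
Product: 6 3-(tert-butyldimethylsilyloxy)-6,6-dimethoxy-5β-drima-2,7,9(11)-triene
Conditions: Ph3PCH3Br, KN(SiMe3)2, toluene, 0 → 80 °C
Reagents that add atoms: methyltriphenylphosphonium bromide, C[P+](c1ccccc1)(c1ccccc1)c1ccccc1.[Br-]
Why: Wittig methylenation of a hindered ketone under forcing conditions; the C9 ketone cannot enolise (C10 quaternary, C6 ketalised), so the basic ylide can only add, and the ketal and silyl enol ether are inert to it.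

**Step 5**
Reactants: 6 3-(tert-butyldimethylsilyloxy)-6,6-dimethoxy-5β-drima-2,7,9(11)-triene
Product: 8 3-(tert-butyldimethylsilyloxy)-6,6-dimethoxy-5β,9βH-drima-2,7-dien-11-ol, via 11-(9-borabicyclononyl) adduct 7 (not isolated)
Conditions: 9-BBN, THF, 0 → 40 °C; then NaBO3·4H2O, H2O, rt
Reagents that add atoms: 9-borabicyclo[3.3.1]nonane (boron stays only in 7), B1C2CCCC1CCC2; sodium perborate (oxygen of the new hydroxyl), [Na+].[Na+].O[B-]1(O)OO[B-](O)(O)OO1
Why: Anti-Markovnikov hydroboration–oxidation; 9-BBN should select the 1,1-disubstituted C9=C11 terminus over the trisubstituted C7=C8 and enol ether alkenes and deliver hydrogen to C9 from the convex β face of the cis-fused bicycle (the face of the C10 methyl and H5, ring A shielding the other), which sets C9 with 9β-H and C11 α.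

**Step 6**
Reactants: 8 3-(tert-butyldimethylsilyloxy)-6,6-dimethoxy-5β,9βH-drima-2,7-dien-11-ol
Product: 10 11-hydroxy-5α,9βH-drim-7-ene-3,6-dione (trans-fused), via cis-fused 5β-dione 9 (not isolated)
Conditions: 1 M HCl, THF, rt; then K2CO3, MeOH, rt
Reagents that add atoms: water, O
Why: Acid hydrolysis of the allylic ketal and the silyl enol ether, then base-mediated epimerisation at C5 (α to the freed C6 ketone), a thermodynamic equilibration of the kind used for 5β to 5α inversion of steroidal 7-en-6-ones; it should favour the trans-decalin and leave the γ-position C9 untouched under this mild base.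

**Step 7**
Reactants: 10 11-hydroxy-5α,9βH-drim-7-ene-3,6-dione
Product: 11 5α,9βH-drim-7-ene-3α,6β,11-triol
Conditions: LiBH(s-Bu)3 (excess), THF, −78 → 0 °C; then aq. NH4Cl
Reagents that add atoms: none
Why: Bulky trialkylborohydride reduction; at C3 the axial trajectory is blocked by the axial hydrogens at C1 and C5, so hydride adds equatorially and gives the axial 3α-alcohol as with 4,4-dimethyl-3-ketones of trans-decalins, while the β,β-disubstituted enone is reduced 1,2 from the α face to the 6β-allylic alcohol, a centre that is removed again in step 9.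

**Step 8**
Reactants: 11 5α,9βH-drim-7-ene-3α,6β,11-triol; 12 isofraxidin (7-hydroxy-6,8-dimethoxycoumarin)
Product: 13 7-[(3α,6β-dihydroxy-5α,9βH-drim-7-en-11-yl)oxy]-6,8-dimethoxycoumarin
Conditions: PPh3, DIAD, THF, 0 °C → rt
Reagents that add atoms: none
Why: Mitsunobu etherification of the acidic coumarin phenol; only the primary C11 hydroxyl should be activated, since the 3α- and 6β-hydroxyls are axial and flanked by quaternary carbons, and with C6 at the alcohol level there is no carbonyl to acidify C9–H towards elimination; no stereocentre is involved.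

**Step 9**
Reactants: 13 7-[(3α,6β-dihydroxy-5α,9βH-drim-7-en-11-yl)oxy]-6,8-dimethoxycoumarin
Product: 14 7-[(3α-hydroxy-6-oxo-5α,9βH-drim-7-en-11-yl)oxy]-6,8-dimethoxycoumarin
Conditions: MnO2 (activated, excess), CH2Cl2, rt
Reagents that add atoms: none
Why: Chemoselective allylic alcohol oxidation with MnO2; only the C6 hydroxyl next to C7=C8 is oxidised, the saturated 3α-hydroxyl is not, and the neutral conditions should neither epimerise C5/C9 nor expel the aryloxide.

**Step 10**
Reactants: 14 7-[(3α-hydroxy-6-oxo-5α,9βH-drim-7-en-11-yl)oxy]-6,8-dimethoxycoumarin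
Product: 15 (3R,5R,9R,10R)-11-[(6,8-dimethoxy-2-oxo-2H-chromen-7-yl)oxy]-6-oxodrim-7-en-3-yl 3-methylbutanoate (target)
Conditions: isovaleryl chloride, pyridine, DMAP (cat.), CH2Cl2, 0 °C → rt
Reagents that add atoms: 3-methylbutanoyl chloride, CC(C)CC(Cl)=O
Why: DMAP-catalysed O-acylation of the axial secondary alcohol with retention at C3 (the C–O bond is not broken), using amine bases too weak to remove the γ-hydrogen at C9.

**Compound list**
1 | 4-methylpent-1-en-3-one | CC(C)C(=O)C=C | starting material
2 | tert-butyldimethyl[(4-methylpenta-1,3-dien-3-yl)oxy]silane | C=CC(O[Si](C)(C)C(C)(C)C)=C(C)C | intermediate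
3 | 4-methoxy-2,6-dimethylphenol | COc1cc(C)c(O)c(C)c1 | starting material
4 | 4,4-dimethoxy-2,6-dimethylcyclohexa-2,5-dien-1-one | COC1(OC)C=C(C)C(=O)C(C)=C1 | intermediate
5 | (5R,10S)-3-(tert-butyldimethylsilyloxy)-6,6-dimethoxy-11-nor-5β-drima-2,7-dien-9-one | O=C1C(C)=CC(OC)(OC)[C@@H]2C(C)(C)C(O[Si](C)(C)C(C)(C)C)=CC[C@]12C | intermediate
6 | 3-(tert-butyldimethylsilyloxy)-6,6-dimethoxy-5β-drima-2,7,9(11)-triene | C=C1C(C)=CC(OC)(OC)[C@@H]2C(C)(C)C(O[Si](C)(C)C(C)(C)C)=CC[C@]12C | intermediate
7 | 9-[3-(tert-butyldimethylsilyloxy)-6,6-dimethoxy-5β,9βH-drima-2,7-dien-11-yl]-9-borabicyclo[3.3.1]nonane | C(B1C2CCCC1CCC2)[C@@H]1C(C)=CC(OC)(OC)[C@@H]2C(C)(C)C(O[Si](C)(C)C(C)(C)C)=CC[C@]12C | intermediate (not isolated)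
8 | 3-(tert-butyldimethylsilyloxy)-6,6-dimethoxy-5β,9βH-drima-2,7-dien-11-ol | OC[C@@H]1C(C)=CC(OC)(OC)[C@@H]2C(C)(C)C(O[Si](C)(C)C(C)(C)C)=CC[C@]12C | intermediate
9 | 11-hydroxy-5β,9βH-drim-7-ene-3,6-dione (cis-fused) | OC[C@@H]1C(C)=CC(=O)[C@@H]2C(C)(C)C(=O)CC[C@]12C | intermediate (not isolated)
10 | 11-hydroxy-5α,9βH-drim-7-ene-3,6-dione (trans-fused) | OC[C@@H]1C(C)=CC(=O)[C@H]2C(C)(C)C(=O)CC[C@]12C | intermediate
11 | 5α,9βH-drim-7-ene-3α,6β,11-triol | OC[C@@H]1C(C)=C[C@@H](O)[C@H]2C(C)(C)[C@H](O)CC[C@]12C | intermediate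
12 | isofraxidin (7-hydroxy-6,8-dimethoxycoumarin) | COc1cc2ccc(=O)oc2c(OC)c1O | starting material
13 | 7-[(3α,6β-dihydroxy-5α,9βH-drim-7-en-11-yl)oxy]-6,8-dimethoxycoumarin | COc1cc2ccc(=O)oc2c(OC)c1OC[C@@H]1C(C)=C[C@@H](O)[C@H]2C(C)(C)[C@H](O)CC[C@]12C | intermediate
14 | 7-[(3α-hydroxy-6-oxo-5α,9βH-drim-7-en-11-yl)oxy]-6,8-dimethoxycoumarin | COc1cc2ccc(=O)oc2c(OC)c1OC[C@@H]1C(C)=CC(=O)[C@H]2C(C)(C)[C@H](O)CC[C@]12C | intermediate
15 | (3R,5R,9R,10R)-11-[(6,8-dimethoxy-2-oxo-2H-chromen-7-yl)oxy]-6-oxodrim-7-en-3-yl 3-methylbutanoate | COc1cc2ccc(=O)oc2c(OC)c1OC[C@@H]1C(C)=CC(=O)[C@H]2C(C)(C)[C@H](OC(=O)CC(C)C)CC[C@]12C | target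

**Step count:** 10 steps in total; longest linear sequence 9 steps (steps 1 and 3–10, or equally steps 2 and 3–10).

**Steps most likely to fail**

Step 3. Both new bonds are made at crowded carbons, and the catalyst must bind a carbonyl flanked by two methyl groups. The cycloaddition may therefore be slow, the Lewis acid may ionise the dimethyl ketal, or face discrimination may be insufficient. The fallback replaces catalyst control by auxiliary control and sets out from 4. Acid-catalysed transketalisation of 4 with threo-1,2-diphenylethane-1,2-diol of the appropriate hand for the (5R,10S) adduct (PPTS, benzene, removal of methanol) gives the C2-symmetric spiro-dioxolane dienone F1. Thermal cycloaddition of F1 with 2 at about 13 kbar in CH2Cl2, without Lewis acid, should give the cis-fused adduct F2. The regiochemistry is again fixed by the single carbonyl, and the face is chosen by the phenyl group that shields one side of the reacting β-carbon. The conditions of steps 4 and 5 then give the 9(11)-methylene triene F3, the 11-boryl adduct F4 (not isolated) and the primary alcohol F5. The conditions of step 6 remove the auxiliary and the silyl group, and the route is rejoined at 10 (via 9).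

Step 5. Hydrogen delivery to C9 may not discriminate the faces well enough, because the C10 methyl also sits on the convex face, and the silyl enol ether may compete for the borane. The fallback puts C9 under thermodynamic instead of kinetic control and sets out from 6. The hydroboration is run as before and the C9-epimeric alcohol F6 is not separated from 8. The conditions of step 6 convert the mixture into 10 and its C9 epimer F8, the latter via the cis-fused C9-epimeric dione F7 (not isolated). Heating the mixture with DBU in toluene at 80 °C equilibrates C9 through the extended dienolate spanning C6 to C9. The 9α (pseudoaxial) hydroxymethyl epimer is expected to dominate because it avoids allylic 1,2-strain with the C8 methyl, the same preference that converts 9β-formyl drim-7-enes into their 9α epimers under base. The route is rejoined at 10.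

Step 8. Displacement at the β-branched C11 by a phenol flanked by two methoxy groups may be sluggish, with competing activation of the allylic 6-hydroxyl or elimination towards C9=C11. The fallback is a stepwise Williamson etherification and sets out from 11. Selective sulfonylation of the primary hydroxyl (MsCl, Et3N, CH2Cl2, −20 °C) gives the 11-methanesulfonate F9. Heating F9 with 12 and Cs2CO3 in DMF at 60–80 °C should give the aryl ether, and the route is rejoined at 13.

**Further compounds**
F1 | step 3 | trans-7,9-dimethyl-2,3-diphenyl-1,4-dioxaspiro[4.5]deca-6,9-dien-8-one (one enantiomer; the SMILES of F1–F5 omit the configuration of the diol auxiliary) | CC1=CC2(C=C(C)C1=O)OC(c1ccccc1)C(c1ccccc1)O2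
F2 | step 3 | (5R,10S)-3-(tert-butyldimethylsilyloxy)-11-nor-5β-drima-2,7-diene-6,9-dione 6-(trans-1,2-diphenylethylene ketal) | O=C1C(C)=CC3(OC(c4ccccc4)C(c4ccccc4)O3)[C@@H]2C(C)(C)C(O[Si](C)(C)C(C)(C)C)=CC[C@]12C
F3 | step 3 | 3-(tert-butyldimethylsilyloxy)-5β-drima-2,7,9(11)-trien-6-one trans-1,2-diphenylethylene ketal | C=C1C(C)=CC3(OC(c4ccccc4)C(c4ccccc4)O3)[C@@H]2C(C)(C)C(O[Si](C)(C)C(C)(C)C)=CC[C@]12C
F4 | step 3 | 11-(9-borabicyclo[3.3.1]nonan-9-yl)-3-(tert-butyldimethylsilyloxy)-5β,9βH-drima-2,7-dien-6-one trans-1,2-diphenylethylene ketal | C(B1C2CCCC1CCC2)[C@@H]1C(C)=CC3(OC(c4ccccc4)C(c4ccccc4)O3)[C@@H]2C(C)(C)C(O[Si](C)(C)C(C)(C)C)=CC[C@]12C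
F5 | step 3 | 3-(tert-butyldimethylsilyloxy)-11-hydroxy-5β,9βH-drima-2,7-dien-6-one trans-1,2-diphenylethylene ketal | OC[C@@H]1C(C)=CC3(OC(c4ccccc4)C(c4ccccc4)O3)[C@@H]2C(C)(C)C(O[Si](C)(C)C(C)(C)C)=CC[C@]12C
F6 | step 5 | 3-(tert-butyldimethylsilyloxy)-6,6-dimethoxy-5β,9αH-drima-2,7-dien-11-ol | OC[C@H]1C(C)=CC(OC)(OC)[C@@H]2C(C)(C)C(O[Si](C)(C)C(C)(C)C)=CC[C@]12C
F7 | step 5 | 11-hydroxy-5β,9αH-drim-7-ene-3,6-dione | OC[C@H]1C(C)=CC(=O)[C@@H]2C(C)(C)C(=O)CC[C@]12C
F8 | step 5 | 11-hydroxy-5α,9αH-drim-7-ene-3,6-dione | OC[C@H]1C(C)=CC(=O)[C@H]2C(C)(C)C(=O)CC[C@]12C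
F9 | step 8 | 3α,6β-dihydroxy-5α,9βH-drim-7-en-11-yl methanesulfonate | CS(=O)(=O)OC[C@@H]1C(C)=C[C@@H](O)[C@H]2C(C)(C)[C@H](O)CC[C@]12C
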